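**Retrosynthetic overview**
1. Target ⇒ decalin hydroxy-aldehyde + isovalerylphloroglucinol, joined and dearomatized in one final flask: reductive C-alkylation at one of the two equivalent ring CH positions, then geminal C-methylation of the other CH (benzene ring → 6,6-dimethylcyclohexadienone).
2. Hydroxy-aldehyde ⇒ Δ3 bicyclic ester: chemo- and face-selective epoxidation, hydride opening (sets C4), primary alcohol → aldehyde.
3. Bicyclic ester ⇒ acyclic (2E,8E)-trienoate by intramolecular Diels–Alder reaction: rings A and B close together (C5–C10 and C1–C2 bonds), and C1, C5, C10 are set from the single stereocentre C7.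
4. Trienoate ⇒ (S)-3-isopropenyl-6-oxoheptanal (two Wittig olefinations, one Horner–Wadsworth–Emmons) ⇒ (4S)-limonene oxide; the arene ⇒ phloroglucinol + isovaleryl chloride.
5. Ring order: rings A and B simultaneously (step 4); the triketone ring is the purchased benzene ring, dearomatized last (step 9).

Assumption: (4S)-limonene 1,2-oxide (cis/trans mixture, sold as (−)-limonene oxide) is commercial; both epoxide diastereomers converge in step 1.

Locants in the Why lines use eudesmane-type numbering of the decalin: C1 carries the one-carbon arm, C4 the carbinol, C5/C10 the ring fusion (CH3 on C10), C7 the isopropenyl group. Ring A is the carbinol ring, ring B the isopropenyl ring.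

**Step 1**
Reactants: 1 (4S)-limonene 1,2-oxide (cis/trans mixture)
Product: 3 (3S)-6-oxo-3-(prop-1-en-2-yl)heptanal, via limonene glycol 2 (not isolated)
Conditions: H5IO6 (1.2 equiv), THF/H2O 5:1, 0 → 23 °C
Reagents that add atoms: water, O
Why: Acid-promoted epoxide hydrolysis to the glycol followed by Malaprade glycol cleavage with periodic acid opens the ring between the two oxygenated carbons, and the only stereocentre (future C7, S) is remote and untouched.

**Step 2**
Reactants: 3 (3S)-6-oxo-3-(prop-1-en-2-yl)heptanal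
Product: 5 (5S,7E)-8-methyl-5-(prop-1-en-2-yl)deca-7,9-dien-2-one, via enal ketone 4 (not isolated)
Conditions: Ph3P=C(CH3)CHO (1.05 equiv), toluene, 90 °C; then Ph3P=CH2 (from Ph3PCH3Br, KN(SiMe3)2, THF; 1.05 equiv), −78 → 0 °C
Reagents that add atoms: 2-(triphenylphosphoranylidene)propanal, CC(C=O)=P(c1ccccc1)(c1ccccc1)c1ccccc1; methyltriphenylphosphonium bromide (used as its ylide), C[P+](c1ccccc1)(c1ccccc1)c1ccccc1.[Br-]
Why: Two Wittig olefinations in one flask: the formyl-stabilized ylide reacts only with the aldehyde and gives the (E)-2-methyl-enal, whose CHO is then methylenated by Ph3P=CH2 at low temperature much faster than the methyl ketone, so the (E)-3-methyl-1,3-diene is built without touching the ketone or the stereocentre.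

**Step 3**
Reactants: 5 (5S,7E)-8-methyl-5-(prop-1-en-2-yl)deca-7,9-dien-2-one
Product: 6 ethyl (2E,6S,8E)-3,9-dimethyl-6-(prop-1-en-2-yl)undeca-2,8,10-trienoate
Conditions: (EtO)2P(O)CH2CO2Et, NaH, THF, 0 → 66 °C; (2E) isomer separated from the minor (2Z) isomer by chromatography (expected about 4:1)
Reagents that add atoms: triethyl phosphonoacetate, CCOC(=O)CP(=O)(OCC)OCC
Why: Horner–Wadsworth–Emmons olefination of the methyl ketone gives mainly the (E)-trisubstituted enoate (ester anti to the chain), the geometry that later places the C1 arm cis to the angular methyl.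

**Step 4**
Reactants: 6 ethyl (2E,6S,8E)-3,9-dimethyl-6-(prop-1-en-2-yl)undeca-2,8,10-trienoate
Product: 7 ethyl (1S,4aR,6S,8aS)-4,8a-dimethyl-6-(prop-1-en-2-yl)-1,2,4a,5,6,7,8,8a-octahydronaphthalene-1-carboxylate
Conditions: BHT (5 mol %), toluene (0.01 M), sealed tube, 190 °C, 36 h; minor diastereomers removed by chromatography
Reagents that add atoms: none
Why: Intramolecular Diels–Alder reaction of a 1,7,9-decatriene-type substrate through the chair-like anti transition state (ester endo, isopropenyl equatorial on the four-carbon tether) forms rings A and B at once, the trans fusion (C5-H/C10-CH3) coming from the anti tether, the cis C1-ester/C10-methyl relation from suprafacial addition to the (E)-enoate, and the sense relative to C7 from the equatorial isopropenyl group.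

**Step 5**
Reactants: 7 ethyl (1S,4aR,6S,8aS)-4,8a-dimethyl-6-(prop-1-en-2-yl)-1,2,4a,5,6,7,8,8a-octahydronaphthalene-1-carboxylate
Product: 8 ethyl (1S,3S,4R,4aS,6S,8aS)-3,4-epoxy-4,8a-dimethyl-6-(prop-1-en-2-yl)decahydronaphthalene-1-carboxylate (epoxide oxygen anti to the 8a-methyl)
Conditions: mCPBA (1.05 equiv), NaHCO3, CH2Cl2, −10 → 0 °C
Reagents that add atoms: mCPBA, OOC(=O)c1cccc(Cl)c1
Why: Prilezhaev epoxidation is faster at the electron-rich trisubstituted ring alkene than at the 1,1-disubstituted isopropenyl group, and the peracid approaches the face opposite the axial angular methyl, which fixes the C4–O bond anti to C10-CH3.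

**Step 6**
Reactants: 8 ethyl (1S,3S,4R,4aS,6S,8aS)-3,4-epoxy-4,8a-dimethyl-6-(prop-1-en-2-yl)decahydronaphthalene-1-carboxylate
Product: 9 [(1S,4S,4aS,6S,8aR)-4-hydroxy-4,8a-dimethyl-6-(prop-1-en-2-yl)decahydronaphthalen-1-yl]methanol
Conditions: LiAlH4 (3 equiv), THF, 0 → 66 °C; Fieser work-up
Reagents that add atoms: none
Why: LiAlH4 reduces the ester to the primary alcohol and opens the trisubstituted epoxide by SN2 hydride attack at the secondary carbon C3 (the tertiary C4 is shielded by the syn-axial methyl), so the C4–O bond set in step 5 is retained as the equatorial tertiary alcohol with an axial methyl.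

**Step 7**
Reactants: 9 [(1S,4S,4aS,6S,8aR)-4-hydroxy-4,8a-dimethyl-6-(prop-1-en-2-yl)decahydronaphthalen-1-yl]methanol
Product: 10 (1S,4S,4aS,6S,8aS)-4-hydroxy-4,8a-dimethyl-6-(prop-1-en-2-yl)decahydronaphthalene-1-carbaldehyde
Conditions: TEMPO (10 mol %), PhI(OAc)2 (1.1 equiv), CH2Cl2, 23 °C
Reagents that add atoms: none
Why: Oxoammonium (TEMPO) oxidation is selective for the primary alcohol while the tertiary carbinol and the alkene are inert, and the formyl group sits equatorial at C1 (the thermodynamic position, so any α-epimerization is self-correcting).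

**Step 8**
Reactants: 11 phloroglucinol; 12 isovaleryl chloride (3-methylbutanoyl chloride)
Product: 13 1-(2,4,6-trihydroxyphenyl)-3-methylbutan-1-one (isovalerylphloroglucinol)
Conditions: AlCl3 (3 equiv), PhNO2/CH2Cl2, 0 → 50 °C; aq. HCl
Reagents that add atoms: none
Why: Friedel–Crafts C-acylation of the highly activated arene stops at the mono-ketone because the chelated acyl group deactivates the ring; no stereocentre is formed.

**Step 9**
Reactants: 10 (1S,4S,4aS,6S,8aS)-4-hydroxy-4,8a-dimethyl-6-(prop-1-en-2-yl)decahydronaphthalene-1-carbaldehyde; 13 1-(2,4,6-trihydroxyphenyl)-3-methylbutan-1-one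
Product: 16 3,5-dihydroxy-4-{[(1R,4S,4aS,6S,8aR)-4-hydroxy-4,8a-dimethyl-6-(prop-1-en-2-yl)decahydronaphthalen-1-yl]methyl}-6,6-dimethyl-2-(3-methylbutanoyl)cyclohexa-2,4-dien-1-one (CNP0490948.1), via C-alkylated acylphloroglucinol 14 (not isolated), via mono-C-methylated arene 15 (not isolated)
Conditions: 13 (1.1 equiv), L-proline (20 mol %), Hantzsch ester (1.2 equiv), MeOH, 45 °C; then NaOMe (6 equiv), MeI (2.3 equiv), 0 → 23 °C; 1 M HCl
Reagents that add atoms: iodomethane, CI
Why: Proposed new method: the proline iminium of 10 is attacked by one of the two mirror-equivalent ring CH carbons of 13, loss of proline gives an ortho-quinone methide that the Hantzsch ester reduces to 14 (closest known chemistry: three-component reductive alkylation of cyclic 1,3-diones and hydroxyquinones, and transfer hydrogenation of ortho-quinone methides), after which the one remaining ring CH is C-methylated twice by MeI/NaOMe (classical alkylative dearomatization of acylphloroglucinols to filicinic-acid-type triketones), the bulky decalinylmethyl group steering the second methyl to the carbon that already carries the first; no new stereocentre is formed and C1 stays equatorial (thermodynamic under enamine equilibration).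

**Compound list**
1 | (4S)-limonene 1,2-oxide (cis/trans mixture) | C=C(C)[C@H]1CCC2(C)OC2C1 | starting material
2 | (4S)-p-menth-8-ene-1,2-diol (limonene glycol; C1/C2 configuration irrelevant) | C=C(C)[C@H]1CCC(C)(O)C(O)C1 | intermediate (not isolated)
3 | (3S)-6-oxo-3-(prop-1-en-2-yl)heptanal | C=C(C)[C@H](CC=O)CCC(C)=O | intermediate
4 | (2E,5S)-2-methyl-8-oxo-5-(prop-1-en-2-yl)non-2-enal | C=C(C)[C@H](C/C=C(\C)C=O)CCC(C)=O | intermediate (not isolated)
5 | (5S,7E)-8-methyl-5-(prop-1-en-2-yl)deca-7,9-dien-2-one | C=C(C)[C@H](C/C=C(\C)C=C)CCC(C)=O | intermediate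
6 | ethyl (2E,6S,8E)-3,9-dimethyl-6-(prop-1-en-2-yl)undeca-2,8,10-trienoate | C=C(C)[C@H](C/C=C(\C)C=C)CC/C(C)=C/C(=O)OCC | intermediate
7 | ethyl (1S,4aR,6S,8aS)-4,8a-dimethyl-6-(prop-1-en-2-yl)-1,2,4a,5,6,7,8,8a-octahydronaphthalene-1-carboxylate | C=C(C)[C@H]1CC[C@]2(C)[C@@H](C(=O)OCC)CC=C(C)[C@H]2C1 | intermediate
8 | ethyl (1S,3S,4R,4aS,6S,8aS)-3,4-epoxy-4,8a-dimethyl-6-(prop-1-en-2-yl)decahydronaphthalene-1-carboxylate | C=C(C)[C@H]1CC[C@]2(C)[C@@H](C(=O)OCC)C[C@@H]3O[C@]3(C)[C@H]2C1 | intermediate
9 | [(1S,4S,4aS,6S,8aR)-4-hydroxy-4,8a-dimethyl-6-(prop-1-en-2-yl)decahydronaphthalen-1-yl]methanol | C=C(C)[C@H]1CC[C@]2(C)[C@@H](CO)CC[C@](C)(O)[C@H]2C1 | intermediate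
10 | (1S,4S,4aS,6S,8aS)-4-hydroxy-4,8a-dimethyl-6-(prop-1-en-2-yl)decahydronaphthalene-1-carbaldehyde | C=C(C)[C@H]1CC[C@]2(C)[C@@H](C=O)CC[C@](C)(O)[C@H]2C1 | intermediate
11 | phloroglucinol (benzene-1,3,5-triol) | Oc1cc(O)cc(O)c1 | starting material
12 | isovaleryl chloride (3-methylbutanoyl chloride) | CC(C)CC(=O)Cl | starting material
13 | 1-(2,4,6-trihydroxyphenyl)-3-methylbutan-1-one | CC(C)CC(=O)c1c(O)cc(O)cc1O | intermediate
14 | 1-(2,4,6-trihydroxy-3-{[(1R,4S,4aS,6S,8aR)-4-hydroxy-4,8a-dimethyl-6-(prop-1-en-2-yl)decahydronaphthalen-1-yl]methyl}phenyl)-3-methylbutan-1-one | C=C(C)[C@H]1CC[C@]2(C)[C@@H](Cc3c(O)cc(O)c(C(=O)CC(C)C)c3O)CC[C@](C)(O)[C@H]2C1 | intermediate (not isolated)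
15 | 1-(2,4,6-trihydroxy-3-methyl-5-{[(1R,4S,4aS,6S,8aR)-4-hydroxy-4,8a-dimethyl-6-(prop-1-en-2-yl)decahydronaphthalen-1-yl]methyl}phenyl)-3-methylbutan-1-one | C=C(C)[C@H]1CC[C@]2(C)[C@@H](Cc3c(O)c(C)c(O)c(C(=O)CC(C)C)c3O)CC[C@](C)(O)[C@H]2C1 | intermediate (not isolated)
16 | 3,5-dihydroxy-4-{[(1R,4S,4aS,6S,8aR)-4-hydroxy-4,8a-dimethyl-6-(prop-1-en-2-yl)decahydronaphthalen-1-yl]methyl}-6,6-dimethyl-2-(3-methylbutanoyl)cyclohexa-2,4-dien-1-one | C=C(C)[C@H]1CC[C@]2(C)[C@@H](CC3=C(O)C(C)(C)C(=O)C(C(=O)CC(C)C)=C3O)CC[C@](C)(O)[C@H]2C1 | target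

**Step count**
Total: 9 steps (steps 1–7 to aldehyde 10, step 8 to arene 13, step 9 union and dearomatization).
Longest linear sequence: 8 steps (1 → 16 through steps 1–7 and 9).

**Three steps most likely to fail, with fallbacks**

Step 9 (one-flask reductive alkylation and dearomative gem-dimethylation). The risks are sluggish condensation of the hindered aldehyde with a phenolic nucleophile, methylation at the carbon bearing the terpenylmethyl group, over-methylation and O-methylation. The fallback sets out from 13 and comes back at 16. Arene 13 is dearomatized on its own with NaOMe/MeI in MeOH to isovalerylfilicinic acid, 3,5-dihydroxy-6,6-dimethyl-2-(3-methylbutanoyl)cyclohexa-2,4-dien-1-one F7, which is separated from under- and over-methylated material. F7, now with a single nucleophilic ring carbon, is joined to 10 with L-proline and Hantzsch ester in CH2Cl2 to give 16 directly, so no methylation is run on the advanced material.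

Step 4 (thermal intramolecular Diels–Alder). The β,β-disubstituted enoate is a weak dienophile and the trans/cis fusion and equatorial/axial isopropenyl ratios may be modest at 190 °C. The fallback sets out from 6 and comes back at 9. Ester 6 is reduced with i-Bu2AlH (CH2Cl2, −78 °C) to the allylic alcohol (2E,6S,8E)-3,9-dimethyl-6-(prop-1-en-2-yl)undeca-2,8,10-trien-1-ol F1 and oxidized with MnO2 to (2E,6S,8E)-3,9-dimethyl-6-(prop-1-en-2-yl)undeca-2,8,10-trienal F2. Me2AlCl (1.1 equiv, CH2Cl2, −78 → −20 °C) then promotes an endo-selective cycloaddition of the activated enal to (1S,4aR,6S,8aS)-4,8a-dimethyl-6-(prop-1-en-2-yl)-1,2,4a,5,6,7,8,8a-octahydronaphthalene-1-carbaldehyde F3. Buffered mCPBA gives the epoxy aldehyde (1S,3S,4R,4aS,6S,8aS)-3,4-epoxy-4,8a-dimethyl-6-(prop-1-en-2-yl)decahydronaphthalene-1-carbaldehyde F4, and LiAlH4 converts F4 into diol 9. This swaps thermal control for Lewis-acid activation with kinetic endo control at low temperature.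

Step 6 (regiochemistry of hydride opening). Attack at C3 is a diequatorial opening, so hydride could instead attack the tertiary carbon or the reaction could stall. The fallback sets out from 8 and comes back at 9. Epoxide 8 is opened with PhSeNa (from PhSeSePh and NaBH4, EtOH, 78 °C); a selenolate cannot substitute at the tertiary carbon, so it gives ethyl (1S,3R,4R,4aS,6S,8aS)-4-hydroxy-4,8a-dimethyl-3-(phenylselanyl)-6-(prop-1-en-2-yl)decahydronaphthalene-1-carboxylate F5. Radical removal of selenium with Bu3SnH/AIBN (toluene, 90 °C) gives the hydroxy ester ethyl (1S,4S,4aS,6S,8aS)-4-hydroxy-4,8a-dimethyl-6-(prop-1-en-2-yl)decahydronaphthalene-1-carboxylate F6, and LiAlH4 at 0 °C, which now only has to reduce the ester, gives 9.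

**Further compounds**
F1 | step 4 | (2E,6S,8E)-3,9-dimethyl-6-(prop-1-en-2-yl)undeca-2,8,10-trien-1-ol | C=C(C)[C@H](C/C=C(\C)C=C)CC/C(C)=C/CO
F2 | step 4 | (2E,6S,8E)-3,9-dimethyl-6-(prop-1-en-2-yl)undeca-2,8,10-trienal | C=C(C)[C@H](C/C=C(\C)C=C)CC/C(C)=C/C=O
F3 | step 4 | (1S,4aR,6S,8aS)-4,8a-dimethyl-6-(prop-1-en-2-yl)-1,2,4a,5,6,7,8,8a-octahydronaphthalene-1-carbaldehyde | C=C(C)[C@H]1CC[C@]2(C)[C@@H](C=O)CC=C(C)[C@H]2C1
F4 | step 4 | (1S,3S,4R,4aS,6S,8aS)-3,4-epoxy-4,8a-dimethyl-6-(prop-1-en-2-yl)decahydronaphthalene-1-carbaldehyde | C=C(C)[C@H]1CC[C@]2(C)[C@@H](C=O)C[C@@H]3O[C@]3(C)[C@H]2C1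
F5 | step 6 | ethyl (1S,3R,4R,4aS,6S,8aS)-4-hydroxy-4,8a-dimethyl-3-(phenylselanyl)-6-(prop-1-en-2-yl)decahydronaphthalene-1-carboxylate | C=C(C)[C@H]1CC[C@]2(C)[C@@H](C(=O)OCC)C[C@@H]([Se]c3ccccc3)[C@](C)(O)[C@H]2C1
F6 | step 6 | ethyl (1S,4S,4aS,6S,8aS)-4-hydroxy-4,8a-dimethyl-6-(prop-1-en-2-yl)decahydronaphthalene-1-carboxylate | C=C(C)[C@H]1CC[C@]2(C)[C@@H](C(=O)OCC)CC[C@](C)(O)[C@H]2C1
F7 | step 9 | 3,5-dihydroxy-6,6-dimethyl-2-(3-methylbutanoyl)cyclohexa-2,4-dien-1-one | CC(C)CC(=O)C1=C(O)C=C(O)C(C)(C)C1=O
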